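The dihydropyran ring of the chroman is opened at C4a–C4 and C3–C2, so that C3–C4 enters as one O-vinyl unit. The key step exploits that quaternary C2 is both an aryl ether carbon and allylic to the C1'=C2' alkene: in an (E)-aryl enol ether whose allylic (R)-carbinol carries a vinyl ether, a [3,3] shift builds C3–C2, relays the carbinol chirality to C2 and leaves C4 as an aldehyde, which the ortho-iodinated carbon C4a captures under CrCl2/NiCl2 in the same flask, closing the ring. The resulting propenyl group is later cleaved to the C2 aldehyde and extended by a Horner–Wadsworth–Emmons reaction with a C15 phosphonate.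

Key step: step 4

Remark: chroman locants (O1, C2, C3, C4, C4a, C8a) and side-chain locants (C1', C2', C3', C4') are used throughout; the stereocentre of the target is (2R), and compounds 1, 2 and 10 are taken as commercial.

Step 1
Reactants: 1 methyl 4-hydroxy-3-iodobenzoate; 2 pent-3-yn-2-one
Product: 3 methyl 3-iodo-4-{[(2E)-4-oxopent-2-en-2-yl]oxy}benzoate
Conditions: 1,4-diazabicyclo[2.2.2]octane (20 mol%), CH2Cl2, 23 °C
Reagents that add atoms: none
Why: Base-catalysed oxa-Michael addition of the acidic phenol to the ynone should give the vinylogous ester, whose preferred E geometry (aryloxy anti to acetyl) is reached by reversible addition–elimination.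

Step 2
Reactants: 3 methyl 3-iodo-4-{[(2E)-4-oxopent-2-en-2-yl]oxy}benzoate
Product: 4 methyl 4-{[(2E,4R)-4-hydroxypent-2-en-2-yl]oxy}-3-iodobenzoate
Conditions: (S)-1-methyl-3,3-diphenyltetrahydro-1H,3H-pyrrolo[1,2-c][1,3,2]oxazaborole (20 mol%), catecholborane, toluene, −78 °C; then MeOH, aq. NaOH wash
Reagents that add atoms: none
Why: In this Corey–Bakshi–Shibata reduction the alkenyl group is the large and methyl the small substituent, so the (S)-oxazaborolidine should give the (R)-carbinol, and catecholborane at low temperature avoids hydroboration of the enol ether.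

Step 3
Reactants: 4 methyl 4-{[(2E,4R)-4-hydroxypent-2-en-2-yl]oxy}-3-iodobenzoate
Product: 5 methyl 4-{[(2E,4R)-4-(ethenyloxy)pent-2-en-2-yl]oxy}-3-iodobenzoate
Conditions: ethyl vinyl ether (solvent), Hg(OCOCF3)2 (10 mol%), Et3N, 23 °C
Reagents that add atoms: ethyl vinyl ether, C=COCC
Why: Mercury-catalysed transfer vinylation of the allylic alcohol under amine buffering should install the vinyl ether without touching the carbinol configuration or the acid-labile aryl enol ether.

Step 4
Reactants: 5 methyl 4-{[(2E,4R)-4-(ethenyloxy)pent-2-en-2-yl]oxy}-3-iodobenzoate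
Product: 7 methyl (2R)-4-hydroxy-2-methyl-2-[(1E)-prop-1-en-1-yl]-3,4-dihydro-2H-1-benzopyran-6-carboxylate (C4 epimers), via aldehyde 6 (not isolated)
Conditions: toluene, 105 °C; then cool, CrCl2 (6 equiv), NiCl2 (2 mol%), DMF, 23 °C; aqueous work-up
Reagents that add atoms: none
Why: Heating triggers a Claisen rearrangement of the allyl vinyl ether, a suprafacial [3,3] shift through a chair transition state that forms C3–C2 and the C1'=C2' alkene and unmasks C4 as the aldehyde of 6. C2 is set by 1,3-chirality transfer from the (R)-carbinol, because the chair with the carbinol methyl pseudo-equatorial is enforced by A(1,3) strain with the C2 methyl (cis to the carbinol carbon in the E-enol ether), which also makes the new alkene E; the step therefore needs an isomerically pure E-enol ether, and the aryloxy donor at the bond-forming terminus should let the shift run below the temperature at which the tertiary allyl aryl ether of 6 would undergo aromatic Claisen rearrangement. Without isolation, zerovalent nickel inserts into the C4a–I bond, the aryl group passes to chromium and the arylchromium adds to the aldehyde (Nozaki–Hiyama–Kishi reaction), forming C4a–C4 and closing the dihydropyran ring by 6-exo-trig carbonyl addition. The closest known reaction types are the chirality-transferring Claisen rearrangement of secondary allyl vinyl ethers and the intramolecular Nozaki–Hiyama–Kishi arylation of aldehydes. The C4 carbinol forms without control and is removed in step 5; organochromium reagents select the aldehyde over the methyl ester, and the neutral conditions are chosen to avoid beta-elimination of the aryloxide from 6.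

Step 5
Reactants: 7 methyl (2R)-4-hydroxy-2-methyl-2-[(1E)-prop-1-en-1-yl]-3,4-dihydro-2H-1-benzopyran-6-carboxylate (C4 epimers)
Product: 8 methyl (2R)-2-methyl-2-[(1E)-prop-1-en-1-yl]-3,4-dihydro-2H-1-benzopyran-6-carboxylate
Conditions: Et3SiH, CF3CO2H, CH2Cl2, −20 to 0 °C
Reagents that add atoms: none
Why: In this ionic hydrogenation the acid should ionise the benzylic C4 alcohol to a cation stabilised by the ring oxygen through C8a, which Et3SiH reduces to CH2 before the tertiary allylic ether at C2 ionises.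

Step 6
Reactants: 8 methyl (2R)-2-methyl-2-[(1E)-prop-1-en-1-yl]-3,4-dihydro-2H-1-benzopyran-6-carboxylate
Product: 9 methyl (2R)-2-formyl-2-methyl-3,4-dihydro-2H-1-benzopyran-6-carboxylate
Conditions: O3, CH2Cl2/MeOH, −78 °C; then Me2S, −78 to 23 °C
Reagents that add atoms: ozone, [O-][O+]=O
Why: Ozonolysis with reductive work-up should cleave the only alkene to the non-enolisable C2 aldehyde, the ester-deactivated arene being inert at −78 °C and the C2 configuration untouched.

Step 7
Reactants: 10 4-(2,6,6-trimethylcyclohex-1-en-1-yl)butan-2-one (dihydro-β-ionone)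
Product: 11 ethyl (2E)-3-methyl-5-(2,6,6-trimethylcyclohex-1-en-1-yl)pent-2-enoate
Conditions: (EtO)2P(O)CH2CO2Et, NaH, THF, 0 to 65 °C; chromatographic removal of the Z isomer
Reagents that add atoms: triethyl phosphonoacetate, CCOC(=O)CP(=O)(OCC)OCC
Why: Horner–Wadsworth–Emmons olefination of the methyl ketone should give the trisubstituted enoate mainly as the E isomer, with the ester anti to the larger alkyl chain.

Step 8
Reactants: 11 ethyl (2E)-3-methyl-5-(2,6,6-trimethylcyclohex-1-en-1-yl)pent-2-enoate
Product: 12 (2E)-3-methyl-5-(2,6,6-trimethylcyclohex-1-en-1-yl)pent-2-en-1-ol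
Conditions: iBu2AlH, CH2Cl2, −78 °C; aq. potassium sodium tartrate
Reagents that add atoms: none
Why: 1,2-Reduction of the unsaturated ester by iBu2AlH should give the allylic alcohol with the E alkene unchanged.

Step 9
Reactants: 12 (2E)-3-methyl-5-(2,6,6-trimethylcyclohex-1-en-1-yl)pent-2-en-1-ol
Product: 13 2-[(3E)-5-bromo-3-methylpent-3-en-1-yl]-1,3,3-trimethylcyclohex-1-ene
Conditions: PBr3, pyridine (cat.), Et2O, 0 °C
Reagents that add atoms: phosphorus tribromide, BrP(Br)Br
Why: SN2 bromination of the primary allylic alcohol via its phosphite ester at low temperature should keep the E geometry and the allylic position.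

Step 10
Reactants: 13 2-[(3E)-5-bromo-3-methylpent-3-en-1-yl]-1,3,3-trimethylcyclohex-1-ene
Product: 14 diethyl [(2E)-3-methyl-5-(2,6,6-trimethylcyclohex-1-en-1-yl)pent-2-en-1-yl]phosphonate
Conditions: P(OEt)3, neat, 130 °C
Reagents that add atoms: triethyl phosphite, CCOP(OCC)OCC
Why: Michaelis–Arbuzov reaction of the primary allylic bromide should give the allylic phosphonate with loss of bromoethane.

Step 11
Reactants: 9 methyl (2R)-2-formyl-2-methyl-3,4-dihydro-2H-1-benzopyran-6-carboxylate; 14 diethyl [(2E)-3-methyl-5-(2,6,6-trimethylcyclohex-1-en-1-yl)pent-2-en-1-yl]phosphonate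
Product: 15 methyl (2R)-2-methyl-2-[(1E,3E)-4-methyl-6-(2,6,6-trimethylcyclohex-1-en-1-yl)hexa-1,3-dien-1-yl]-3,4-dihydro-2H-1-benzopyran-6-carboxylate
Conditions: 14, n-BuLi, THF, −78 °C; then 9, −78 to 23 °C
Reagents that add atoms: none
Why: Horner–Wadsworth–Emmons reaction of the lithiated allylic phosphonate through its α-carbon with the non-enolisable aldehyde should form the E C1'=C2' alkene and hence the E,E-diene, leaving the methyl ester and C2 untouched.

Step 12
Reactants: 15 methyl (2R)-2-methyl-2-[(1E,3E)-4-methyl-6-(2,6,6-trimethylcyclohex-1-en-1-yl)hexa-1,3-dien-1-yl]-3,4-dihydro-2H-1-benzopyran-6-carboxylate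
Product: 17 (2R)-2-methyl-2-[(1E,3E)-4-methyl-6-(2,6,6-trimethylcyclohex-1-en-1-yl)hexa-1,3-dien-1-yl]-3,4-dihydro-2H-1-benzopyran-6-carboxylic acid (target), via lithium carboxylate 16 (not isolated)
Conditions: LiOH, THF/MeOH/H2O, 40 °C; then 1 M HCl to pH 4, 0 °C
Reagents that add atoms: lithium hydroxide, [Li+].[OH-]
Why: Saponification of the methyl benzoate followed by mild acidification should give the acid, the tertiary allylic ether and the diene being stable to base.

Compound list
1 | methyl 4-hydroxy-3-iodobenzoate | COC(=O)c1ccc(O)c(I)c1 | starting material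
2 | pent-3-yn-2-one | CC#CC(C)=O | starting material
3 | methyl 3-iodo-4-{[(2E)-4-oxopent-2-en-2-yl]oxy}benzoate | COC(=O)c1ccc(O/C(C)=C/C(C)=O)c(I)c1 | intermediate
4 | methyl 4-{[(2E,4R)-4-hydroxypent-2-en-2-yl]oxy}-3-iodobenzoate | COC(=O)c1ccc(O/C(C)=C/[C@@H](C)O)c(I)c1 | intermediate
5 | methyl 4-{[(2E,4R)-4-(ethenyloxy)pent-2-en-2-yl]oxy}-3-iodobenzoate | COC(=O)c1ccc(O/C(C)=C/[C@@H](C)OC=C)c(I)c1 | intermediate
6 | methyl 3-iodo-4-{[(3R,4E)-3-methyl-1-oxohex-4-en-3-yl]oxy}benzoate | COC(=O)c1ccc(O[C@](C)(CC=O)/C=C/C)c(I)c1 | intermediate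
7 | methyl (2R)-4-hydroxy-2-methyl-2-[(1E)-prop-1-en-1-yl]-3,4-dihydro-2H-1-benzopyran-6-carboxylate (C4 epimers) | C/C=C/[C@@]1(C)CC(O)c2cc(C(=O)OC)ccc2O1 | intermediate
8 | methyl (2R)-2-methyl-2-[(1E)-prop-1-en-1-yl]-3,4-dihydro-2H-1-benzopyran-6-carboxylate | C/C=C/[C@@]1(C)CCc2cc(C(=O)OC)ccc2O1 | intermediate
9 | methyl (2R)-2-formyl-2-methyl-3,4-dihydro-2H-1-benzopyran-6-carboxylate | O=C[C@@]1(C)CCc2cc(C(=O)OC)ccc2O1 | intermediate
10 | 4-(2,6,6-trimethylcyclohex-1-en-1-yl)butan-2-one (dihydro-β-ionone) | CC(=O)CCC1=C(C)CCCC1(C)C | starting material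
11 | ethyl (2E)-3-methyl-5-(2,6,6-trimethylcyclohex-1-en-1-yl)pent-2-enoate | CCOC(=O)/C=C(\C)CCC1=C(C)CCCC1(C)C | intermediate
12 | (2E)-3-methyl-5-(2,6,6-trimethylcyclohex-1-en-1-yl)pent-2-en-1-ol | OC/C=C(\C)CCC1=C(C)CCCC1(C)C | intermediate
13 | 2-[(3E)-5-bromo-3-methylpent-3-en-1-yl]-1,3,3-trimethylcyclohex-1-ene | BrC/C=C(\C)CCC1=C(C)CCCC1(C)C | intermediate
14 | diethyl [(2E)-3-methyl-5-(2,6,6-trimethylcyclohex-1-en-1-yl)pent-2-en-1-yl]phosphonate | CCOP(=O)(OCC)C/C=C(\C)CCC1=C(C)CCCC1(C)C | intermediate
15 | methyl (2R)-2-methyl-2-[(1E,3E)-4-methyl-6-(2,6,6-trimethylcyclohex-1-en-1-yl)hexa-1,3-dien-1-yl]-3,4-dihydro-2H-1-benzopyran-6-carboxylate | CC1=C(CC/C(C)=C/C=C/[C@@]2(C)CCc3cc(C(=O)OC)ccc3O2)C(C)(C)CCC1 | intermediate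
16 | lithium (2R)-2-methyl-2-[(1E,3E)-4-methyl-6-(2,6,6-trimethylcyclohex-1-en-1-yl)hexa-1,3-dien-1-yl]-3,4-dihydro-2H-1-benzopyran-6-carboxylate | CC1=C(CC/C(C)=C/C=C/[C@@]2(C)CCc3cc(C(=O)[O-])ccc3O2)C(C)(C)CCC1.[Li+] | intermediate
17 | (2R)-2-methyl-2-[(1E,3E)-4-methyl-6-(2,6,6-trimethylcyclohex-1-en-1-yl)hexa-1,3-dien-1-yl]-3,4-dihydro-2H-1-benzopyran-6-carboxylic acid | CC1=C(CC/C(C)=C/C=C/[C@@]2(C)CCc3cc(C(=O)O)ccc3O2)C(C)(C)CCC1 | target

Total step count: 12. Longest linear sequence: 8 steps (steps 1 to 6, 11 and 12); the side-chain branch (steps 7 to 10) joins at step 11.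

Steps most likely to fail

Step 4. The beta-aryloxy aldehyde may lose the aryloxide by beta-elimination before the arylchromium adds, or the chirality transfer may leak through a boat transition state. The fallback sets out from 4. An Eschenmoser–Claisen rearrangement with N,N-dimethylacetamide dimethyl acetal (toluene, 110 °C) should give, with the same sense of chirality transfer, the elimination-resistant amide methyl 4-{[(3R,4E)-1-(dimethylamino)-3-methyl-1-oxohex-4-en-3-yl]oxy}-3-iodobenzoate F1. Iodine–magnesium exchange with iPrMgCl·LiCl (THF, −40 °C) and Parham-type intramolecular acylation by the amide should then close the ring to methyl (2R)-2-methyl-4-oxo-2-[(1E)-prop-1-en-1-yl]-3,4-dihydro-2H-1-benzopyran-6-carboxylate F2. Luche reduction (NaBH4, CeCl3, MeOH) of F2 comes back to the route at 7.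

Step 2. The vinylogous ester carbonyl may be reduced sluggishly or with poor facial discrimination, and the enol ether may be hydroborated. The fallback sets out from 3 and uses resolution instead of asymmetric reduction. Luche reduction (NaBH4, CeCl3, MeOH) should give racemic methyl 4-{[(2E)-4-hydroxypent-2-en-2-yl]oxy}-3-iodobenzoate F3. Candida antarctica lipase B with vinyl acetate should acylate the R enantiomer, in line with the usual preference of this lipase for secondary methyl carbinols, to methyl 4-{[(2E,4R)-4-(acetyloxy)pent-2-en-2-yl]oxy}-3-iodobenzoate F4. The unreacted methyl 4-{[(2E,4S)-4-hydroxypent-2-en-2-yl]oxy}-3-iodobenzoate F5 is separated. Methanolysis of F4 (K2CO3, MeOH) comes back to the route at 4.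

Step 5. Acid may ionise the tertiary allylic C2–O bond and open the ring in competition with reduction at the benzylic position. The fallback sets out from 7 and replaces the cationic by a radical deoxygenation (Barton–McCombie). 1,1'-Thiocarbonyldiimidazole (CH2Cl2, 23 °C) should give methyl (2R)-4-[(1H-imidazol-1-ylcarbonothioyl)oxy]-2-methyl-2-[(1E)-prop-1-en-1-yl]-3,4-dihydro-2H-1-benzopyran-6-carboxylate F6. Bu3SnH with azobisisobutyronitrile (toluene, 80 °C) comes back to the route at 8.

Further compounds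
F1 | step 4 | methyl 4-{[(3R,4E)-1-(dimethylamino)-3-methyl-1-oxohex-4-en-3-yl]oxy}-3-iodobenzoate | COC(=O)c1ccc(O[C@](C)(CC(=O)N(C)C)/C=C/C)c(I)c1
F2 | step 4 | methyl (2R)-2-methyl-4-oxo-2-[(1E)-prop-1-en-1-yl]-3,4-dihydro-2H-1-benzopyran-6-carboxylate | C/C=C/[C@@]1(C)CC(=O)c2cc(C(=O)OC)ccc2O1
F3 | step 2 | methyl 4-{[(2E)-4-hydroxypent-2-en-2-yl]oxy}-3-iodobenzoate (racemic) | COC(=O)c1ccc(O/C(C)=C/C(C)O)c(I)c1
F4 | step 2 | methyl 4-{[(2E,4R)-4-(acetyloxy)pent-2-en-2-yl]oxy}-3-iodobenzoate | COC(=O)c1ccc(O/C(C)=C/[C@@H](C)OC(C)=O)c(I)c1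
F5 | step 2 | methyl 4-{[(2E,4S)-4-hydroxypent-2-en-2-yl]oxy}-3-iodobenzoate | COC(=O)c1ccc(O/C(C)=C/[C@H](C)O)c(I)c1
F6 | step 5 | methyl (2R)-4-[(1H-imidazol-1-ylcarbonothioyl)oxy]-2-methyl-2-[(1E)-prop-1-en-1-yl]-3,4-dihydro-2H-1-benzopyran-6-carboxylate | C/C=C/[C@@]1(C)CC(OC(=S)n2ccnc2)c2cc(C(=O)OC)ccc2O1
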